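The route disconnects the O1–C8a aryl ether of the pyran ring after formally replacing the C3–H by a second hydroxymethyl group. C3 lies between two CH2 groups (C2 and C4), so this change gives an achiral 2-aryl-2-(2-iodobenzyl)propane-1,3-diol whose two CH2OH arms are enantiotopic. A chiral copper(I)–diamine catalyst joins one of them to the iodinated carbon, which closes the pyran ring and fixes C3 as a quaternary stereocentre in one operation. The unused CH2OH is then oxidised and excised as CO with retention, leaving the C3–H of the (S)-isoflavan. The phenol is carried as a benzyl ether to the last step.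

Key step: step 9

Remarks and assumptions
- Structure check: the target is (3S). The diol and the chroman alcohol of the key step are consistent with it and need no correction. The alcohol 12 is (S), the aldehyde 13 is (R) and the isoflavans 14 and 15 are (S); the spatial arrangement is the same throughout, and the letter changes only because CHO outranks C2 in the CIP order.
- Precursor design: the diol is kept as the aryl iodide with the C7 phenol as a benzyl ether. A free phenol would itself be O-arylated, the iodide offsets the hindrance of the flanking C8 methoxy group, and benzyl survives hydride, base, copper and rhodium and leaves by hydrogenolysis.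
- Iodine placement: iodine is introduced by electrophilic iodination ortho to a free 3-hydroxyl (the isovanillin pattern) and the hydroxyl is then methylated. Ortho-lithiation of an O-benzylvanillin derivative is avoided because the formyl group must first be masked and the OCH2Ph group can itself be lithiated.
- Ester reduction: DIBAL-H is used instead of LiAlH4 to protect the C–I bond and to avoid retro-aldol loss of formaldehyde.
- Assumption: the sense of induction of the chiral diamine on this 2-aryl diol cannot be predicted with certainty. The ligand antipode that gives the (S)-alcohol is fixed by a small screen, and the route is written for that antipode.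
- Assumption: 4-(benzyloxy)-3-hydroxybenzaldehyde is taken as a commercial starting material.

Step 1
Reactants: 1 1,2,3,4-tetramethoxybenzene
Product: 2 1-bromo-2,3,4,5-tetramethoxybenzene
Conditions: NBS (1.0 equiv), MeCN, 0 °C → rt
Reagents that add atoms: N-bromosuccinimide, O=C1CCC(=O)N1Br
Why: Electrophilic aromatic bromination, in which the two free ring positions of 1 are equivalent and each is para to a methoxy group, so one equivalent of NBS should give a single monobromide.

Step 2
Reactants: 2 1-bromo-2,3,4,5-tetramethoxybenzene; 3 diethyl malonate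
Product: 4 diethyl 2-(2,3,4,5-tetramethoxyphenyl)malonate
Conditions: Pd(dba)2 (2 mol%), P(t-Bu)3·HBF4 (4 mol%), K3PO4, toluene, 70 °C
Reagents that add atoms: none
Why: Palladium-catalysed α-arylation of a malonate enolate, in which the bulky electron-rich phosphine should drive oxidative addition of the electron-rich bromide and C–C reductive elimination, while the acidic product rests as its enolate and so is not arylated twice.

Step 3
Reactants: 5 4-(benzyloxy)-3-hydroxybenzaldehyde
Product: 6 4-(benzyloxy)-3-hydroxy-2-iodobenzaldehyde
Conditions: ICl, pyridine, 1,4-dioxane, 0 °C → rt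
Reagents that add atoms: iodine monochloride, ClI
Why: Electrophilic aromatic iodination of a phenol, in which the free 3-hydroxyl should steer iodine to C2, the ortho position next to the formyl group, as in the 2-halogenation of isovanillin, while its other ortho position carries the benzyloxy group.

Step 4
Reactants: 6 4-(benzyloxy)-3-hydroxy-2-iodobenzaldehyde
Product: 7 4-(benzyloxy)-2-iodo-3-methoxybenzaldehyde
Conditions: MeI, K2CO3, DMF, rt
Reagents that add atoms: iodomethane, CI
Why: Williamson O-methylation, an SN2 reaction of the acidic ortho-iodophenoxide with iodomethane that leaves the aldehyde and the aryl iodide untouched.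

Step 5
Reactants: 7 4-(benzyloxy)-2-iodo-3-methoxybenzaldehyde
Product: 8 [4-(benzyloxy)-2-iodo-3-methoxyphenyl]methanol
Conditions: NaBH4, MeOH–THF, 0 °C
Reagents that add atoms: none
Why: Borohydride 1,2-reduction of the aldehyde, to which the aryl iodide and the benzyl ether are inert.

Step 6
Reactants: 8 [4-(benzyloxy)-2-iodo-3-methoxyphenyl]methanol
Product: 9 1-(benzyloxy)-4-(bromomethyl)-3-iodo-2-methoxybenzene
Conditions: PBr3, CH2Cl2, 0 °C; used at once
Reagents that add atoms: phosphorus tribromide, BrP(Br)Br
Why: Conversion of a benzylic alcohol into the bromide by SN2 displacement of its phosphite ester with bromide, mild enough for the benzyl ether, the electron-rich bromide being taken on without storage.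

Step 7
Reactants: 4 diethyl 2-(2,3,4,5-tetramethoxyphenyl)malonate; 9 1-(benzyloxy)-4-(bromomethyl)-3-iodo-2-methoxybenzene
Product: 10 diethyl 2-{[4-(benzyloxy)-2-iodo-3-methoxyphenyl]methyl}-2-(2,3,4,5-tetramethoxyphenyl)malonate
Conditions: NaH, THF–DMF, 0 °C → rt
Reagents that add atoms: none
Why: Malonic ester alkylation, an SN2 reaction of the sodium enolate of 4 with the benzylic bromide, which builds the quaternary carbon without over-alkylation because 4 has only one acidic hydrogen, and which leaves the aryl iodide alone.

Step 8
Reactants: 10 diethyl 2-{[4-(benzyloxy)-2-iodo-3-methoxyphenyl]methyl}-2-(2,3,4,5-tetramethoxyphenyl)malonate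
Product: 11 2-{[4-(benzyloxy)-2-iodo-3-methoxyphenyl]methyl}-2-(2,3,4,5-tetramethoxyphenyl)propane-1,3-diol
Conditions: DIBAL-H (6 equiv), CH2Cl2, −78 → 0 °C; Rochelle salt work-up
Reagents that add atoms: none
Why: Hydride reduction of both esters by DIBAL-H, chosen because its covalent aluminium alkoxides resist retro-aldol loss of formaldehyde at the quaternary carbon and because it leaves the aryl iodide intact.

Step 9
Reactants: 11 2-{[4-(benzyloxy)-2-iodo-3-methoxyphenyl]methyl}-2-(2,3,4,5-tetramethoxyphenyl)propane-1,3-diol
Product: 12 [(3S)-7-(benzyloxy)-8-methoxy-3-(2,3,4,5-tetramethoxyphenyl)-3,4-dihydro-2H-chromen-3-yl]methanol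
Conditions: CuI (10 mol%), chiral C2-symmetric cyclic 1,2-diamine L* (20 mol%, e.g. one antipode of 2,3-diphenylpiperazine), Cs2CO3, MeCN, 25–50 °C, 0.05 M
Reagents that add atoms: none
Why: Caesium carbonate delivers one hydroxymethyl group as an alkoxide to the diamine-bound copper(I), the C8a–I bond adds oxidatively to give a seven-membered aryl–copper(III) alkoxide, and C–O reductive elimination forms the O1–C8a bond. The closest known reaction type is the copper-catalysed enantioselective intramolecular Ullmann O-arylation that desymmetrises 2-(2-iodobenzyl)propane-1,3-diols to chroman-3-ylmethanols. The pyran ring closes in a formal 6-exo-trig sense at C8a, the breaking C–I bond lying outside the new ring. C3 becomes a quaternary stereocentre, and its configuration is set by the chiral diamine on copper, which decides which of the two enantiotopic CH2OH groups is bound in the ring-forming event (catalyst control, the substrate being achiral). The step needs enantiotopic-group selectivity and ring closure in preference to intermolecular etherification: the single aryl halide, made an iodide because the neighbouring C8 methoxy group hinders oxidative addition, the favourable six-membered ring and the dilution secure the latter, and the spare hydroxyl has no halide left to react with once the ring is closed.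

Step 10
Reactants: 12 [(3S)-7-(benzyloxy)-8-methoxy-3-(2,3,4,5-tetramethoxyphenyl)-3,4-dihydro-2H-chromen-3-yl]methanol
Product: 13 (3R)-7-(benzyloxy)-8-methoxy-3-(2,3,4,5-tetramethoxyphenyl)-3,4-dihydro-2H-chromene-3-carbaldehyde
Conditions: Dess–Martin periodinane, CH2Cl2, 0 °C → rt
Reagents that add atoms: none
Why: Dess–Martin oxidation of the hindered neopentyl-type primary alcohol to the aldehyde, which cannot epimerise because C3 carries no hydrogen.

Step 11
Reactants: 13 (3R)-7-(benzyloxy)-8-methoxy-3-(2,3,4,5-tetramethoxyphenyl)-3,4-dihydro-2H-chromene-3-carbaldehyde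
Product: 14 (3S)-7-(benzyloxy)-8-methoxy-3-(2,3,4,5-tetramethoxyphenyl)-3,4-dihydro-2H-chromene
Conditions: RhCl(PPh3)3 (1.1 equiv), PhCN, 130–160 °C
Reagents that add atoms: none
Why: Tsuji–Wilkinson decarbonylation, in which formyl C–H oxidative addition to rhodium(I), CO extrusion and C–H reductive elimination all occur at the metal, so hydrogen should take the place of the formyl group with retention at C3.

Step 12
Reactants: 14 (3S)-7-(benzyloxy)-8-methoxy-3-(2,3,4,5-tetramethoxyphenyl)-3,4-dihydro-2H-chromene
Product: 15 (3S)-8-methoxy-3-(2,3,4,5-tetramethoxyphenyl)-3,4-dihydro-2H-chromen-7-ol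
Conditions: H2 (1 atm), 10% Pd/C, EtOAc–MeOH, rt
Reagents that add atoms: none
Why: Catalytic hydrogenolysis of the benzyl aryl ether, which should free the C7 phenol without touching the methyl ethers, the chroman C–O bonds or the C3 stereocentre.

Compound list
1 | 1,2,3,4-tetramethoxybenzene | COc1ccc(OC)c(OC)c1OC | starting material
2 | 1-bromo-2,3,4,5-tetramethoxybenzene | COc1cc(Br)c(OC)c(OC)c1OC | intermediate
3 | diethyl malonate | CCOC(=O)CC(=O)OCC | starting material
4 | diethyl 2-(2,3,4,5-tetramethoxyphenyl)malonate | CCOC(=O)C(C(=O)OCC)c1cc(OC)c(OC)c(OC)c1OC | intermediate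
5 | 4-(benzyloxy)-3-hydroxybenzaldehyde | O=Cc1ccc(OCc2ccccc2)c(O)c1 | starting material
6 | 4-(benzyloxy)-3-hydroxy-2-iodobenzaldehyde | O=Cc1ccc(OCc2ccccc2)c(O)c1I | intermediate
7 | 4-(benzyloxy)-2-iodo-3-methoxybenzaldehyde | O=Cc1ccc(OCc2ccccc2)c(OC)c1I | intermediate
8 | [4-(benzyloxy)-2-iodo-3-methoxyphenyl]methanol | OCc1ccc(OCc2ccccc2)c(OC)c1I | intermediate
9 | 1-(benzyloxy)-4-(bromomethyl)-3-iodo-2-methoxybenzene | BrCc1ccc(OCc2ccccc2)c(OC)c1I | intermediate
10 | diethyl 2-{[4-(benzyloxy)-2-iodo-3-methoxyphenyl]methyl}-2-(2,3,4,5-tetramethoxyphenyl)malonate | CCOC(=O)C(Cc1ccc(OCc2ccccc2)c(OC)c1I)(C(=O)OCC)c1cc(OC)c(OC)c(OC)c1OC | intermediate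
11 | 2-{[4-(benzyloxy)-2-iodo-3-methoxyphenyl]methyl}-2-(2,3,4,5-tetramethoxyphenyl)propane-1,3-diol | COc1cc(C(CO)(CO)Cc2ccc(OCc3ccccc3)c(OC)c2I)c(OC)c(OC)c1OC | intermediate
12 | [(3S)-7-(benzyloxy)-8-methoxy-3-(2,3,4,5-tetramethoxyphenyl)-3,4-dihydro-2H-chromen-3-yl]methanol | COc1cc([C@@]2(CO)COc3c(ccc(OCc4ccccc4)c3OC)C2)c(OC)c(OC)c1OC | intermediate
13 | (3R)-7-(benzyloxy)-8-methoxy-3-(2,3,4,5-tetramethoxyphenyl)-3,4-dihydro-2H-chromene-3-carbaldehyde | COc1cc([C@@]2(C=O)COc3c(ccc(OCc4ccccc4)c3OC)C2)c(OC)c(OC)c1OC | intermediate
14 | (3S)-7-(benzyloxy)-8-methoxy-3-(2,3,4,5-tetramethoxyphenyl)-3,4-dihydro-2H-chromene | COc1cc([C@H]2COc3c(ccc(OCc4ccccc4)c3OC)C2)c(OC)c(OC)c1OC | intermediate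
15 | (3S)-8-methoxy-3-(2,3,4,5-tetramethoxyphenyl)-3,4-dihydro-2H-chromen-7-ol | COc1cc([C@H]2COc3c(ccc(O)c3OC)C2)c(OC)c(OC)c1OC | target

Total step count: 12.
Longest linear sequence: 10 steps (steps 3–12, from 5 to 15). The other branch (steps 1 and 2) joins at step 7.

Steps most likely to fail

Step 9 (key step). The copper–diamine complex may discriminate poorly between the two enantiotopic hydroxymethyl groups of a diol that carries a bulky aryl group on the prochiral carbon. Oxidative addition next to the methoxy group may also be slow, so that unselective background coupling or intermolecular etherification competes. The fallback sets out from 11 and comes back at 12; it sets the stereocentre with an enzyme and then closes the ring without a chiral catalyst. Lipase-catalysed desymmetrising acetylation of 11 (Pseudomonas cepacia lipase or CAL-B, vinyl acetate, MTBE, rt, enzyme fixed by screen) should give (2S)-3-[4-(benzyloxy)-2-iodo-3-methoxyphenyl]-2-(hydroxymethyl)-2-(2,3,4,5-tetramethoxyphenyl)propyl acetate F1. A 1,3-diol monoacetate can racemise by acyl migration under base, so the free hydroxyl is capped at once (MOMCl, iPr2NEt, CH2Cl2, 0 °C) to give (2S)-3-[4-(benzyloxy)-2-iodo-3-methoxyphenyl]-2-[(methoxymethoxy)methyl]-2-(2,3,4,5-tetramethoxyphenyl)propyl acetate F2. Methanolysis of the acetate (K2CO3, MeOH, rt) gives (2R)-3-[4-(benzyloxy)-2-iodo-3-methoxyphenyl]-2-[(methoxymethoxy)methyl]-2-(2,3,4,5-tetramethoxyphenyl)propan-1-ol F3. An ordinary intramolecular Ullmann etherification (CuI, 1,10-phenanthroline, Cs2CO3, toluene, 100 °C) closes the ring to (3R)-7-(benzyloxy)-8-methoxy-3-[(methoxymethoxy)methyl]-3-(2,3,4,5-tetramethoxyphenyl)chromane F4, and mild acid (HCl, MeOH, 40 °C) releases 12.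

Step 11. CO extrusion from the hindered acyl–rhodium at a quaternary carbon may be slow. The tertiary benzylic alkyl–rhodium hydride may also leak into β-hydride elimination and re-addition, which erodes the configuration, or into β-aryloxide elimination, which opens the pyran ring. The fallback sets out from 13 and comes back at 14; it gives up the C3 configuration and sets it anew by asymmetric hydrogenation. Baeyer–Villiger oxidation of 13 (mCPBA, NaHCO3, CH2Cl2, 0 °C), with migration of the tertiary benzylic carbon, should give (3R)-7-(benzyloxy)-8-methoxy-3-(2,3,4,5-tetramethoxyphenyl)chroman-3-yl formate F5. Acid-promoted E1 loss of formic acid (p-TsOH, toluene, 80 °C) gives the conjugated 7-(benzyloxy)-8-methoxy-3-(2,3,4,5-tetramethoxyphenyl)-2H-chromene F6. Iridium-catalysed asymmetric hydrogenation of this isoflav-3-ene (Ir–phosphine-oxazoline BArF catalyst, antipode chosen for the (S)-product, H2 50 bar, CH2Cl2, rt) gives 14 and leaves the benzyl ether in place.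

Step 2. C–C reductive elimination from the hindered, electron-rich aryl–palladium malonate may stall, and protodebromination may take over. The fallback sets out from 2 and comes back at 4; it builds the malonate by C-acylation of an arylacetate instead of by arylation of a malonate. Negishi-type coupling of 2 with the Reformatsky reagent BrZnCH2CO2Et (Pd(dba)2, XPhos, THF, rt–60 °C) should give ethyl 2-(2,3,4,5-tetramethoxyphenyl)acetate F7. Crossed Claisen ethoxycarbonylation (NaH, diethyl carbonate, THF, reflux) then gives 4.

Further compounds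
F1 | step 9 | (2S)-3-[4-(benzyloxy)-2-iodo-3-methoxyphenyl]-2-(hydroxymethyl)-2-(2,3,4,5-tetramethoxyphenyl)propyl acetate | COc1cc([C@@](CO)(COC(C)=O)Cc2ccc(OCc3ccccc3)c(OC)c2I)c(OC)c(OC)c1OC
F2 | step 9 | (2S)-3-[4-(benzyloxy)-2-iodo-3-methoxyphenyl]-2-[(methoxymethoxy)methyl]-2-(2,3,4,5-tetramethoxyphenyl)propyl acetate | COc1cc([C@@](COCOC)(COC(C)=O)Cc2ccc(OCc3ccccc3)c(OC)c2I)c(OC)c(OC)c1OC
F3 | step 9 | (2R)-3-[4-(benzyloxy)-2-iodo-3-methoxyphenyl]-2-[(methoxymethoxy)methyl]-2-(2,3,4,5-tetramethoxyphenyl)propan-1-ol | COc1cc([C@@](COCOC)(CO)Cc2ccc(OCc3ccccc3)c(OC)c2I)c(OC)c(OC)c1OC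
F4 | step 9 | (3R)-7-(benzyloxy)-8-methoxy-3-[(methoxymethoxy)methyl]-3-(2,3,4,5-tetramethoxyphenyl)chromane | COc1cc([C@@]2(COCOC)COc3c(ccc(OCc4ccccc4)c3OC)C2)c(OC)c(OC)c1OC
F5 | step 11 | (3R)-7-(benzyloxy)-8-methoxy-3-(2,3,4,5-tetramethoxyphenyl)chroman-3-yl formate | COc1cc([C@@]2(OC=O)COc3c(ccc(OCc4ccccc4)c3OC)C2)c(OC)c(OC)c1OC
F6 | step 11 | 7-(benzyloxy)-8-methoxy-3-(2,3,4,5-tetramethoxyphenyl)-2H-chromene | COc1cc(C2=Cc3ccc(OCc4ccccc4)c(OC)c3OC2)c(OC)c(OC)c1OC
F7 | step 2 | ethyl 2-(2,3,4,5-tetramethoxyphenyl)acetate | CCOC(=O)Cc1cc(OC)c(OC)c(OC)c1OC
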